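Slowness is no worry in this flask: the half-life of the starting complex by step 1, with the whole charge of incoming ligand counted as present at once, is 0.24 d, far shorter than the 12 d allowed, so I ask what the ligand can buy.

    starting complex + incoming ligand → leaving ligand + complex with one exchanged (k1 = 3.01 L mol⁻¹ h⁻¹)
    complex with one exchanged + incoming ligand → leaving ligand + complex with two exchanged (k2 = 4.05 L mol⁻¹ h⁻¹)

starting complex 44 mM; incoming ligand 39.6 mM (fed, over 15 h); leaving ligand 88.0 mM; time 12 d

- the reaction counts as stopped when no species that holds the starting complex changes by six tenths of a point or more over the second half of the time
- run time (flask): 12 d

* which holds at 12 d: what has brought the reaction to rest, or that it has not come to rest (the incoming ligand has run out first / it is still moving / all of the starting complex has reacted)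
* part of the starting complex gone at 12 d
* the complex with one exchanged standing at 12 d, as a percentage of the starting complex charged
* the complex with two exchanged standing at 12 d, as a percentage of the starting complex charged

- The charge is 0.900 equivalents of incoming ligand. At one ligand per starting complex lost, that gives 90.0% conversion.
- But step 2 competes for the ligand, and its constant is the larger. Both rates carry c(incoming ligand) as a factor, so it cancels from their ratio, which leaves c(complex with one exchanged)/c(starting complex) times the rate constant of step 2 over that of step 1, the selectivity factor 1.35.
- The ligand spent per starting complex lost is therefore 1 plus the selectivity factor times c(complex with one exchanged)/c(starting complex). This cost starts at 1. If it ends near two, its mean is 1.50 and the conversion is 60.0%.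
- That end value is a guess, so I test it. With m the share of starting complex left, the share with one exchanged is a = (m − m^κ)/(κ − 1), where κ is the selectivity factor. A trial m of 40.0% gives a = 31.4% and an end cost of 2.06, so the guess holds up.
- The ligand needed is 2(1 − m) − a, here 0.886 equivalents. Spending the remainder at that end cost brings the conversion to 60.7%. I commit to that, with 31.4% one exchanged and 29.3% two exchanged.
- One doubt remains: the ligand thins out and slows. At those shares I reckon its half-life at 0.267 d, shorter than 12 d, and by that estimate <0.001% of it stands at the end, so I take it as the limiting reagent.
- The forecast says that the incoming ligand has run out first, with 60.7% conversion, 31.4% one exchanged and 29.3% two exchanged, holding that “the feed timing drops out”.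
- In the flask at 12 d, the incoming ligand has run out first, with 60.7% conversion, 31.4% one exchanged and 29.3% two exchanged.
- A neighbour flask charged with 67 mM of incoming ligand holds 1.52 equivalents, its other charges as in the recipe. I repeat the reckoning with the same 1.35: a trial m of 14.3% gives a = 20.2%, a cost of 2.91 and 1.51 equivalents needed, so the conversion comes to 86.0%. That neighbour stands at 86.1% conversion, with 19.9% one exchanged and 66.2% two exchanged.

All constants stand for no real mixture.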